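What share of the charged G stands as J at the end of this flask, and does any of the offered changes raise it?

G 2.8 M; D 5.6 mM; time 10 s

* J at 10 s, in percent of the G charged
* the change that raises the amount of J at 10 s, in percent of the G charged most ("none" if none brings more than 2 percentage points) (Wednesday's / Monday's / Thursday's / none)
* amount of J at 10 s, in percent of the G charged, after Thursday's

- Wednesday's: doubling the solubility in step 3, all else as stated
- Monday's: doubling the dissolution coefficient of step 3, all else as stated
- Thursday's: doubling the amount of D, all else as stated

- solid, in amounts per volume of the solution: G
- at the start none of G is in solution
- run time (flask): 10 s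

    J + D ⇌ Q + D, rate k1*[D]*[J] forward; the back reaction follows from the equilibrium constant (K1 = 7.7, k1 = 490 L mol⁻¹ s⁻¹)
    L + D ⇌ J + D, rate k2*[L]*[D] forward; the back reaction follows from the equilibrium constant (K2 = 3.3, k2 = 95 L mol⁻¹ s⁻¹)
    G ⇌ L, rate k3*(cs3 - [L]) while solid is left; crystals form when [L] > cs3 (cs3 = 1.9 M, k3 = 0.47 s⁻¹)
    Q + D ⇌ L + D, rate k4*[D]*[Q] forward; the back reaction follows from the equilibrium constant (k4 = 82 L mol⁻¹ s⁻¹)

G dissolves to L, and D carries the dissolved material round a ring, from L to J, from J to Q and from Q back to L, with each link running both ways and D coming out unchanged. Follow one molecule through this reckoning of my own. Into a solution kept empty, and with solid never running out, step 3 can deliver at most 319% of the charge by 10 s, which is more than the charge, so at that pace G should last about 3.14 s. With D as charged, the forward half-lives are 1.3 s for L, 0.25 s for J and 1.5 s for Q, each shorter than the 6.86 s that remain, so the molecule can cross its links repeatedly. Once each link is crossed as often forward as back, the molecule spends 3.3 times as long as J as it does as L, and 7.7 times as long as Q as it does as J. The link from Q to L carries the inverse of those two constants and so agrees with them. The chance of finding a ringed molecule as J is therefore 3.3 divided by 29.7, which gives 11.1%; this is the ring share of J, the mark of thermodynamic control. L's share, 3.36%, is less than the 67.9% of the charge that saturation allows, so no solid should remain. The ring share contains neither D, which Thursday's doubles, nor the dissolution coefficient of step 3, which Monday's doubles, nor its solubility, which Wednesday's doubles, so this reckoning commits to 11.1% for J, before and after Thursday's, and to no useful change.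

The forecast gives 11.1%, none as the best change and 11.1% after Thursday's, on the ground that “None of the three changes alters that equilibrium and each only gets there sooner”.

The flask gives 11.1% as J at 10 s, none as the best change and 11.1% after Thursday's. J already reads 11.1% at 5.00 s and still reads 11.1% at 100 s, so the reading at the asked time is a plateau. The ring share multiplied by 7.7 gives 85.5% as Q, and the flask holds 85.5% of Q at 10.0 s.

For the neighbouring flask charged with 1.7 M of G, the ring share contains no charge, so it again gives 11.1% as J. That flask, simulated, gives 11.1%.

The constants used here were drawn at random within sensible limits; the rest is arithmetic.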